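**Plan**

- Retrosynthetic cuts: the C8 ester, the C13 methylidene and the C12/C14 oxidation levels are removed first. C7–C11 and C8–C9 are then cut together, C1=C10 reverting to a C1 sulfone and a C9 methylidene. Last come O6–C12 (haloacetal), C1–C10 (Morita–Baylis–Hillman) and C6–C7 (vinyllithium addition).
- Enabling feature: C7 carries C11 and C8 carries C9, and the oxolane ring (O, C6, C7, C11, C12) shares the C6–C7 bond with the ten-membered ring. A C11 radical tethered through O6 can therefore add to C7 of a C7=C8 enol ether and pass the radical to C8, which closes onto C9.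
- Forward order: nerol gives the C1–C6 epoxy aldehyde; the chain is joined at C6–C7, then O6–C12, then C1–C10; one radical cascade closes the five-membered lactol ring and then the ten-membered ring.
- Stereochemistry: C4/C5 from Sharpless epoxidation, C6 from Felkin–Anh addition to the cis-epoxy aldehyde, C7 from the 5-exo transition state, C8 and the ring-cis C1=C10 from the macrocyclization.

Key step: step 15

Remark: atoms are numbered as in the germacrane skeleton of the target (C1–C10 ring, C11–C13 lactone carbons, C14 formyl carbon, C15 methyl); the target is 4R,5S,6S,7R,8R with a cis epoxide and a trans-fused lactone.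
Assumption: the ten-membered ring closure is taken to give the 8R ether drawn for 23; C8 is the one centre that substrate geometry does not predictably control.

**Route**

Step 1
Reactants: 1 nerol
Product: 2 (2S,3R)-2,3-epoxynerol
Conditions: Ti(OiPr)4 (cat.), L-(+)-diethyl tartrate (cat.), t-BuOOH, 4 Å MS, CH2Cl2, −20 °C
Reagents that add atoms: tert-butyl hydroperoxide CC(C)(C)OO
Why: Katsuki–Sharpless asymmetric epoxidation of the Z allylic alcohol, in which the L-(+)-tartrate catalyst delivers oxygen to the face that gives the (2S,3R) cis-epoxide, fixing C4 (R) and C5 (S) while the remote trisubstituted alkene is untouched.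

Step 2
Reactants: 2 (2S,3R)-2,3-epoxynerol
Product: 3 (2S,3R)-2,3-epoxyneryl tert-butyldimethylsilyl ether
Conditions: TBSCl, imidazole, CH2Cl2, 0 °C → rt
Reagents that add atoms: tert-butyldimethylsilyl chloride CC(C)(C)[Si](C)(C)Cl
Why: Standard silylation of the primary alcohol, so that the hydroxyl does not meet ozone and methanolic NaOH in the next step.

Step 3
Reactants: 3 (2S,3R)-2,3-epoxyneryl tert-butyldimethylsilyl ether
Product: 4 methyl 3-[(2R,3S)-3-(tert-butyldimethylsilyloxymethyl)-2-methyloxiran-2-yl]propanoate
Conditions: O3, NaOH (2.5 M in MeOH), CH2Cl2, −78 °C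
Reagents that add atoms: ozone [O-][O+]=O; methanol CO
Why: Ozonolysis in methanolic NaOH (Marshall oxidative cleavage) should convert the trisubstituted alkene directly into the C1 methyl ester, the epoxide and silyl ether being inert at −78 °C.

Step 4
Reactants: 4 methyl 3-[(2R,3S)-3-(tert-butyldimethylsilyloxymethyl)-2-methyloxiran-2-yl]propanoate
Product: 5 methyl 3-[(2R,3S)-3-(hydroxymethyl)-2-methyloxiran-2-yl]propanoate
Conditions: Bu4NF, AcOH, THF, 0 °C → rt
Reagents that add atoms: none
Why: Fluoride-induced Si–O cleavage, buffered with acetic acid so that the liberated alkoxide neither undergoes Payne rearrangement nor attacks the ester.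

Step 5
Reactants: 5 methyl 3-[(2R,3S)-3-(hydroxymethyl)-2-methyloxiran-2-yl]propanoate
Product: 6 methyl 3-[(2R,3R)-3-formyl-2-methyloxiran-2-yl]propanoate
Conditions: Dess–Martin periodinane, pyridine, CH2Cl2, 0 °C → rt
Reagents that add atoms: none
Why: Dess–Martin oxidation gives the α,β-epoxy aldehyde without touching epoxide or ester, pyridine buffering the acetic acid formed.

Step 6
Reactants: 7 4-methoxybenzyl alcohol; 8 ethyl vinyl ether
Product: 9 4-methoxybenzyl vinyl ether
Conditions: Pd(OAc)2 (cat.), 1,10-phenanthroline (cat.), ethyl vinyl ether (excess), CH2Cl2, rt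
Reagents that add atoms: none
Why: Palladium-catalysed transfer vinylation (transetherification), driven to the benzylic vinyl ether by the excess of vinyl donor under neutral conditions.

Step 7
Reactants: 9 4-methoxybenzyl vinyl ether
Product: 11 (Z)-2-bromovinyl 4-methoxybenzyl ether, via dibromide 10 (not isolated)
Conditions: Br2, CH2Cl2, −78 °C; then i-Pr2NEt, −78 → 40 °C
Reagents that add atoms: bromine BrBr
Why: Bromine adds to the electron-rich vinyl ether faster than it substitutes the anisole ring, and amine-promoted dehydrobromination of the α-bromo ether through its oxocarbenium ion gives the 2-bromovinyl ether, the Z isomer being favoured as for the ethyl analogue.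

Step 8
Reactants: 11 (Z)-2-bromovinyl 4-methoxybenzyl ether; 6 methyl 3-[(2R,3R)-3-formyl-2-methyloxiran-2-yl]propanoate
Product: 13 methyl 3-[(2R,3S)-3-[(1S,2Z)-1-hydroxy-3-(4-methoxybenzyloxy)prop-2-enyl]-2-methyloxiran-2-yl]propanoate, via vinyllithium 12 (not isolated)
Conditions: 11, t-BuLi (2 equiv per 11), Et2O, −78 °C; then 6, THF, −78 °C; NH4Cl (aq)
Reagents that add atoms: none
Why: Bromine–lithium exchange gives the chelation-stabilized Z-alkoxyvinyllithium, which adds to the aldehyde far faster than to the ester and in the Felkin–Anh sense anti to the epoxide C–O bond (reinforced by the cis C3 branch on C4), setting C6 (S) anti to the epoxide oxygen.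

Step 9
Reactants: 13 epoxy carbinol; 8 ethyl vinyl ether
Product: 15 O6-(2-bromo-1-ethoxyethyl) acetal of 13 (acetal carbon as a mixture), via α-bromo ether 14 (not isolated)
Conditions: Br2, ethyl vinyl ether (slight excess over Br2), CH2Cl2, −78 °C; then 13, i-Pr2NEt, −78 → 0 °C
Reagents that add atoms: bromine BrBr
Why: Two-stage haloacetalization (Ueno–Stork precursor synthesis) in which bromine is consumed by ethyl vinyl ether before the substrate is added, so the substrate's own enol ether never meets electrophilic bromine, and the amine buffer protects the acid-labile γ-alkoxy enol ether while the α-bromo ether alkylates the alcohol.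

Step 10
Reactants: 15 bromoacetal ester
Product: 16 O6-(1-ethoxy-2-iodoethyl) acetal (iodoacetal ester)
Conditions: NaI, NaHCO3, acetone, reflux, dark
Reagents that add atoms: sodium iodide [Na+].[I-]
Why: Finkelstein exchange, needed because stannyl radicals abstract iodine about a hundred times faster than they add to the 2-(sulfonylalkyl)acrylate built later, whereas bromine abstraction would only be competitive with that addition.

Step 11
Reactants: 16 iodoacetal ester
Product: 17 iodoacetal aldehyde (C1 aldehyde)
Conditions: i-Bu2AlH (1.1 equiv), CH2Cl2, −78 °C; MeOH, then aqueous tartrate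
Reagents that add atoms: none
Why: Partial ester reduction, in which i-Bu2AlH at −78 °C stops at the tetrahedral aluminium hemiacetal and releases the aldehyde on work-up, with iodide, acetal, enol ether and epoxide inert at this temperature.

Step 12
Reactants: 17 iodoacetal aldehyde; 18 methyl acrylate
Product: 19 Morita–Baylis–Hillman alcohol (C1 carbinol bearing the 2-methylidene methyl ester; C1 epimers)
Conditions: DABCO (1 equiv), methyl acrylate (5 equiv), MeOH, rt, dark
Reagents that add atoms: none
Why: Morita–Baylis–Hillman reaction of an unhindered aliphatic aldehyde forms C1–C10, the new carbinol centre being left as a mixture because C1 becomes sp2 in step 15.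

Step 13
Reactants: 19 Morita–Baylis–Hillman alcohol
Product: 20 C1 acetate of 19
Conditions: Ac2O, pyridine, DMAP (cat.), CH2Cl2, 0 °C
Reagents that add atoms: acetic anhydride CC(=O)OC(C)=O
Why: Standard acylation of the secondary allylic alcohol, kept cold and short to avoid allylic transposition of the acetate.

Step 14
Reactants: 20 C1 acetate; 21 sodium benzenesulfinate
Product: 22 cascade precursor: open-chain iodoacetal of the C6 carbinol with Z enol ether, cis epoxide and C1 phenylsulfonyl 2-methylidene ester (acetal carbon and C1 as mixtures)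
Conditions: PhSO2Na (1.2 equiv), DABCO (0.3 equiv), THF/H2O, rt
Reagents that add atoms: none
Why: Lewis-base-catalysed allylic substitution of a Morita–Baylis–Hillman acetate (SN2' by DABCO, then SN2' by sulfinate on the allylammonium ion) returns the sulfur nucleophile to the secondary carbon C1 and leaves the C9 methylidene in place.

Step 15
Reactants: 22 cascade precursor
Product: 23 bicyclic lactol ethyl ether fused to the ten-membered epoxy enoate: methyl (1(10)E,4R,5S,6S,7R,8R)-4,5:6,12-diepoxy-12-ethoxy-8-(4-methoxybenzyloxy)-13-norgermacr-1(10)-en-14-oate (C12 epimers)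
Conditions: (Bu3Sn)2 (1.5 equiv), degassed benzene (2 mM), hν (sunlamp, Pyrex), 25–30 °C
Reagents that add atoms: none
Why: Proposed new method: stannyl radicals from photolysed (Bu3Sn)2 abstract iodine, the C11 radical closes 5-exo-trig onto C7 of the enol ether (lactol ring), the nucleophilic α-alkoxy radical at C8 closes 10-endo-trig onto the methylidene C9 of the acrylate (carbocycle), and the C10 radical expels PhSO2• from C1 to form C1=C10, the sulfonyl radical being taken up by tin; no hydrogen donor is present, so the slow macrocyclization is not cut short by reduction. The closest known reactions are Ueno–Stork haloacetal cyclization with trapping of the cyclized radical, radical allyl transfer to 2-(sulfonylmethyl)acrylates under ditin photolysis and Porter-type radical macrocyclization onto acrylates, which have not been joined in one ring-forming cascade. C7 is set trans to the C5 substituent on C6 by the chair-like 5-exo transition state, reinforced by allylic 1,3-strain of the Z enol ether, which holds C6–H in the alkene plane and the epoxide on the face away from the tether. C8 is set by the face of the planar radical that C9 can reach inside the forming ring; 8R corresponds to the ether oxygen anti to C7–C11 across an extended C6–C7–C8–C9 backbone and is the least secure element. The C1=C10 bond is forced ring-cis (E) by the ten-membered ring, chemoselectivity rests on polarity matching at both additions, and high dilution at ambient temperature is chosen to suppress oligomerization and β-scission of the α-benzyloxy radical.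

Step 16
Reactants: 23 cascade product
Product: 24 C14 allylic alcohol (lactol ethyl ether, C8 4-methoxybenzyl ether)
Conditions: i-Bu2AlH (2.5 equiv), CH2Cl2, −78 °C
Reagents that add atoms: none
Why: 1,2-Reduction of the conjugated ester by excess i-Bu2AlH at −78 °C gives the allylic alcohol, with acetal, epoxide and ether untouched.

Step 17
Reactants: 24 C14 allylic alcohol
Product: 25 C8,C14 bis(4-methoxybenzyl) ether (lactol ethyl ether)
Conditions: NaH, 4-methoxybenzyl chloride, Bu4NI (cat.), THF/DMF, 0 °C → rt
Reagents that add atoms: 4-methoxybenzyl chloride COc1ccc(CCl)cc1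
Why: Williamson etherification of the primary allylic alkoxide masks C14 for the enolate chemistry with a group that later leaves together with the C8 ether.

Step 18
Reactants: 25 bis(4-methoxybenzyl) ether
Product: 26 lactol (C12 hemiacetal, anomers)
Conditions: AcOH/THF/H2O (3:1:1), 35 °C, stopped at full conversion
Reagents that add atoms: water O
Why: Specific-acid hydrolysis of the 2-alkoxyoxolane acetal, which should ionize faster than the epoxide because the latter is deactivated by the adjacent C6 oxygen.

Step 19
Reactants: 26 lactol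
Product: 27 γ-lactone (12,6-olide) with C8 and C14 4-methoxybenzyl ethers
Conditions: (n-Pr4N)RuO4 (cat.), N-methylmorpholine N-oxide, 4 Å MS, CH2Cl2, rt
Reagents that add atoms: none
Why: Ley–Griffith oxidation converts the lactol into the trans-fused γ-lactone under neutral conditions.

Step 20
Reactants: 27 γ-lactone
Product: 30 α-methylene lactone (C11=C13) with C8 and C14 4-methoxybenzyl ethers, via Mannich base 28 (not isolated), via ammonium iodide 29 (not isolated)
Conditions: LiN(i-Pr)2, THF, −78 °C; CH2=NMe2+ I−, −78 → 0 °C; then MeI, MeOH, rt; then NaHCO3 (aq), EtOAc, rt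
Reagents that add atoms: N,N-dimethylmethyleneiminium iodide C=[N+](C)C.[I-]
Why: Eschenmoser methylenation, in which the lithium enolate of the lactone (the only acidic C–H left) undergoes a Mannich reaction and quaternization followed by mild base-induced elimination gives the exocyclic alkene.

Step 21
Reactants: 30 α-methylene lactone
Product: 32 8-hydroxy-14-oxo lactone (hydroxy enal), via diol 31 (not isolated)
Conditions: DDQ (2.6 equiv), CH2Cl2/pH 7 buffer, 0 °C → rt; NaHCO3 wash; then MnO2, CH2Cl2, rt
Reagents that add atoms: none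
Why: DDQ cleaves both 4-methoxybenzyl ethers oxidatively at neutral pH, and MnO2 then oxidizes only the primary allylic alcohol to the enal, leaving the secondary C8 alcohol free.

Step 22
Reactants: 32 hydroxy enal; 33 isovaleric anhydride
Product: 34 CNP0260081.1, (1(10)E,4R,5S,6S,7R,8R)-4,5-epoxy-8-(3-methylbutanoyloxy)-14-oxogermacra-1(10),11(13)-dien-12,6-olide
Conditions: isovaleric anhydride, DMAP (cat.), pyridine, CH2Cl2, 0 °C → rt
Reagents that add atoms: none
Why: DMAP-catalysed acylation of the secondary alcohol proceeds with retention at C8 and gives the target.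

**Compound list**

1 | nerol | CC(C)=CCC/C(C)=C\CO | starting material
2 | (2S,3R)-2,3-epoxynerol | CC(C)=CCC[C@@]1(C)O[C@H]1CO | intermediate
3 | (2S,3R)-2,3-epoxyneryl tert-butyldimethylsilyl ether | CC(C)=CCC[C@@]1(C)O[C@H]1CO[Si](C)(C)C(C)(C)C | intermediate
4 | methyl 3-[(2R,3S)-3-(tert-butyldimethylsilyloxymethyl)-2-methyloxiran-2-yl]propanoate | COC(=O)CC[C@@]1(C)O[C@H]1CO[Si](C)(C)C(C)(C)C | intermediate
5 | methyl 3-[(2R,3S)-3-(hydroxymethyl)-2-methyloxiran-2-yl]propanoate | COC(=O)CC[C@@]1(C)O[C@H]1CO | intermediate
6 | methyl 3-[(2R,3R)-3-formyl-2-methyloxiran-2-yl]propanoate | COC(=O)CC[C@@]1(C)O[C@H]1C=O | intermediate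
7 | 4-methoxybenzyl alcohol | COc1ccc(CO)cc1 | starting material
8 | ethyl vinyl ether | C=COCC | starting material
9 | 4-methoxybenzyl vinyl ether | C=COCc1ccc(OC)cc1 | intermediate
10 | 1,2-dibromoethyl 4-methoxybenzyl ether (not isolated) | BrCC(Br)OCc1ccc(OC)cc1 | intermediate
11 | (Z)-2-bromovinyl 4-methoxybenzyl ether | Br/C=C\OCc1ccc(OC)cc1 | intermediate
12 | (Z)-2-(4-methoxybenzyloxy)vinyllithium (not isolated) | [Li]/C=C\OCc1ccc(OC)cc1 | intermediate
13 | methyl 3-[(2R,3S)-3-[(1S,2Z)-1-hydroxy-3-(4-methoxybenzyloxy)prop-2-enyl]-2-methyloxiran-2-yl]propanoate (4R,5S,6S, anti epoxy alcohol) | COC(=O)CC[C@@]1(C)O[C@H]1[C@@H](O)/C=C\OCc1ccc(OC)cc1 | intermediate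
14 | 1,2-dibromo-1-ethoxyethane (not isolated) | CCOC(Br)CBr | intermediate
15 | O6-(2-bromo-1-ethoxyethyl) acetal of 13 (acetal epimers) | CCOC(CBr)O[C@@H](/C=C\OCc1ccc(OC)cc1)[C@@H]1O[C@]1(C)CCC(=O)OC | intermediate
16 | O6-(1-ethoxy-2-iodoethyl) acetal, C1 methyl ester | CCOC(CI)O[C@@H](/C=C\OCc1ccc(OC)cc1)[C@@H]1O[C@]1(C)CCC(=O)OC | intermediate
17 | iodoacetal C1 aldehyde | CCOC(CI)O[C@@H](/C=C\OCc1ccc(OC)cc1)[C@@H]1O[C@]1(C)CCC=O | intermediate
18 | methyl acrylate | C=CC(=O)OC | starting material
19 | Morita–Baylis–Hillman alcohol (C1 epimers) | CCOC(CI)O[C@@H](/C=C\OCc1ccc(OC)cc1)[C@@H]1O[C@]1(C)CCC(O)C(=C)C(=O)OC | intermediate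
20 | C1 acetate of 19 | CCOC(CI)O[C@@H](/C=C\OCc1ccc(OC)cc1)[C@@H]1O[C@]1(C)CCC(OC(C)=O)C(=C)C(=O)OC | intermediate
21 | sodium benzenesulfinate | [Na+].[O-]S(=O)c1ccccc1 | starting material
22 | cascade precursor, C1 phenylsulfonyl 2-methylidene ester with iodoacetal, Z enol ether and cis epoxide | CCOC(CI)O[C@@H](/C=C\OCc1ccc(OC)cc1)[C@@H]1O[C@]1(C)CCC(S(=O)(=O)c1ccccc1)C(=C)C(=O)OC | intermediate
23 | bicyclic lactol ethyl ether fused to the ten-membered epoxy enoate (C12 epimers) | C1C(OCC)O[C@H]2[C@H]1[C@H](OCc3ccc(OC)cc3)C/C(C(=O)OC)=C\CC[C@@]1(C)O[C@@H]21 | intermediate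
24 | C14 allylic alcohol | C1C(OCC)O[C@H]2[C@H]1[C@H](OCc3ccc(OC)cc3)C/C(CO)=C\CC[C@@]1(C)O[C@@H]21 | intermediate
25 | C8,C14 bis(4-methoxybenzyl) ether, lactol ethyl ether | C1C(OCC)O[C@H]2[C@H]1[C@H](OCc3ccc(OC)cc3)C/C(COCc3ccc(OC)cc3)=C\CC[C@@]1(C)O[C@@H]21 | intermediate
26 | lactol | C1C(O)O[C@H]2[C@H]1[C@H](OCc3ccc(OC)cc3)C/C(COCc3ccc(OC)cc3)=C\CC[C@@]1(C)O[C@@H]21 | intermediate
27 | γ-lactone | C1C(=O)O[C@H]2[C@H]1[C@H](OCc3ccc(OC)cc3)C/C(COCc3ccc(OC)cc3)=C\CC[C@@]1(C)O[C@@H]21 | intermediate
28 | C11 dimethylaminomethyl lactone, Mannich base (not isolated) | CN(C)CC1C(=O)O[C@H]2[C@H]1[C@H](OCc3ccc(OC)cc3)C/C(COCc3ccc(OC)cc3)=C\CC[C@@]1(C)O[C@@H]21 | intermediate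
29 | trimethylammonium iodide of 28 (not isolated) | C[N+](C)(C)CC1C(=O)O[C@H]2[C@H]1[C@H](OCc3ccc(OC)cc3)C/C(COCc3ccc(OC)cc3)=C\CC[C@@]1(C)O[C@@H]21.[I-] | intermediate
30 | α-methylene lactone, bis(4-methoxybenzyl) ether | C=C1C(=O)O[C@H]2[C@H]1[C@H](OCc3ccc(OC)cc3)C/C(COCc3ccc(OC)cc3)=C\CC[C@@]1(C)O[C@@H]21 | intermediate
31 | C8,C14 diol (not isolated) | C=C1C(=O)O[C@H]2[C@H]1[C@H](O)C/C(CO)=C\CC[C@@]1(C)O[C@@H]21 | intermediate
32 | 8-hydroxy-14-oxo lactone | C=C1C(=O)O[C@H]2[C@H]1[C@H](O)C/C(C=O)=C\CC[C@@]1(C)O[C@@H]21 | intermediate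
33 | isovaleric anhydride | CC(C)CC(=O)OC(=O)CC(C)C | starting material
34 | CNP0260081.1 | C=C1C(=O)O[C@H]2[C@H]1[C@H](OC(=O)CC(C)C)C/C(C=O)=C\CC[C@@]1(C)O[C@@H]21 | target

**Step count**

Total step count: 22. Longest linear sequence: 20 steps (steps 1–5 and 8–22, from nerol).

**Steps most likely to fail**

1. Step 15 (proposed cascade). The ten-membered closure may be too slow, so that the C8 radical is lost to β-scission of the benzylic ether or to oligomerization, or C9 may reach the wrong face of the C8 radical. The fallback separates the two C–C bond formations with known reactions, setting out from aldehyde 17 and returning at 23.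
   - Wittig methylenation of 17 (Ph3PCH3Br, KN(SiMe3)2, THF) would give the terminal alkene F1.
   - Photolysis of F1 with (Bu3Sn)2 in the presence of excess methyl 2-[(phenylsulfonyl)methyl]acrylate F2 (from commercial methyl 2-(bromomethyl)acrylate and 21) would effect Ueno–Stork cyclization with intermolecular allyl transfer to the C8 radical. This would give the oxolane diene F3, with C8 then set under open-chain control.
   - Ring-closing metathesis of F3 with the second-generation Hoveyda–Grubbs catalyst, (H2IMes)Cl2Ru=CH(2-i-PrOC6H4), at high dilution would close C1=C10 with loss of ethene and rejoin the route at 23.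

2. Step 14. The sulfinate may attack the wrong allylic terminus, or the sulfonyl group may shift 1,3 afterwards, draining the branched sulfone into the conjugated primary isomer. The fallback bypasses the sulfone, setting out from acetate 20 and returning at 23.
   - Slow addition of Bu3SnH with AIBN to 20 in benzene at 80 °C and high dilution would run the same 5-exo closure followed by a Porter-type reductive macrocyclization onto the 2-substituted acrylate, giving the β-acetoxy ester F4.
   - DBU would then eliminate acetic acid across C1–C10 to give 23.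

3. Step 18. Acid may open the epoxide, by hydration or by transannular attack of the C1=C10 alkene, at a rate close to that of acetal hydrolysis. The fallback makes the alkene electron-poor before the acid step, setting out from allylic alcohol 24 and returning at 27.
   - MnO2 would oxidize 24 to the enal F5.
   - The same aqueous acetic acid hydrolysis would give the lactol enal F6.
   - (n-Pr4N)RuO4 with N-methylmorpholine N-oxide would give the lactone enal F7.
   - NaBH4/CeCl3 (Luche reduction) would reduce only the aldehyde, giving the lactone alcohol F8.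
   - NaH and 4-methoxybenzyl chloride would then give 27.

**Further compounds**

F1 | step 15 | iodoacetal with C1 vinyl group (methylenation product of 17) | CCOC(CI)O[C@@H](/C=C\OCc1ccc(OC)cc1)[C@@H]1O[C@]1(C)CCC=C
F2 | step 15 | methyl 2-[(phenylsulfonyl)methyl]acrylate | C=C(CS(=O)(=O)c1ccccc1)C(=O)OC
F3 | step 15 | oxolane lactol ethyl ether with C8 2-(methoxycarbonyl)allyl chain and C1 vinyl group | C1C(OCC)O[C@@H]([C@H]1[C@H](OCc1ccc(OC)cc1)CC(=C)C(=O)OC)[C@@H]1O[C@]1(C)CCC=C
F4 | step 14 | bicyclic 1-acetoxy-1,10-dihydro ester (C1 and C10 epimers) | C1C(OCC)O[C@H]2[C@H]1[C@H](OCc3ccc(OC)cc3)CC(C(=O)OC)C(OC(C)=O)CC[C@@]1(C)O[C@@H]21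
F5 | step 18 | C14 enal, lactol ethyl ether | C1C(OCC)O[C@H]2[C@H]1[C@H](OCc3ccc(OC)cc3)C/C(C=O)=C\CC[C@@]1(C)O[C@@H]21
F6 | step 18 | C14 enal, lactol | C1C(O)O[C@H]2[C@H]1[C@H](OCc3ccc(OC)cc3)C/C(C=O)=C\CC[C@@]1(C)O[C@@H]21
F7 | step 18 | C14 enal, γ-lactone | C1C(=O)O[C@H]2[C@H]1[C@H](OCc3ccc(OC)cc3)C/C(C=O)=C\CC[C@@]1(C)O[C@@H]21
F8 | step 18 | C14 allylic alcohol, γ-lactone | C1C(=O)O[C@H]2[C@H]1[C@H](OCc3ccc(OC)cc3)C/C(CO)=C\CC[C@@]1(C)O[C@@H]21
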